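## Retrosynthetic overview

1. The target is epicatechin-(4β→8)-epigallocatechin 3-O-gallate-(4β→8)-epicatechin-(4β→8)-catechin. Units are counted 1 to 4 from the top epicatechin, with flavan numbering and rings A (phloroglucinol), B (2-aryl) and C (pyran) in each unit.
2. Late disconnections: all benzyl ethers (hydrogenolysis), then the C4(unit 2)–C8(unit 3) bond. This bond is made by ionizing the C4 ester of a unit 1–unit 2 flavan-3,4-diol bis-gallate in the presence of benzylated procyanidin B1 (units 3 and 4).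
3. Key disconnection: ring C of unit 2 is cut at O1–C2 and C4a–C4. This gives a phenol (ring A of unit 2, already carrying unit 1 on C8) and a cis-2,3-epoxy aldehyde that brings C2, C3, C4 and ring B.
4. Enabling feature: in ring A of unit 2 the hydroxyl on C8a and the neighbouring C4a–H form an O,C-bis-nucleophile with only one open ortho carbon. C2–C3–C4 can be a 1,3-bis-electrophile because C2 is benzylic to the 4-oxygenated ring B and C4 can hold an oxygen that is later exchanged for C8 of unit 3. Only the epoxide is set by catalysis; C2 follows by inversion and C4 by relay from C3.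
5. Ring order: rings C of units 1, 3 and 4 are bought with the natural flavan-3-ols. Ring C of unit 2 is the only ring made, after unit 1 is joined to ring A and before units 3–4 are attached.

Key step: step 9

Remark: the carbinol carbon C4 of unit 2 is created in step 9 without control and is drawn without configuration in 14, 15 and 17; both epimers converge in step 13, where this carbon is ionized.

## Route

Step 1
Reactants: 1 (−)-epicatechin
Product: 2 tetra-O-benzylepicatechin (5,7,3',4'-benzyl ethers)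
Conditions: BnBr (4.4 equiv), K2CO3, DMF, 0 °C → rt
Reagents that add atoms: benzyl bromide, BrCc1ccccc1
Why: Williamson etherification of the four phenols, which are far more acidic than the C3 alcohol, so the secondary hydroxyl should stay free and no stereocenter is touched.

Step 2
Reactants: 2 tetra-O-benzylepicatechin
Product: 3 tetra-O-benzyl-4β-(2-ethoxyethoxy)epicatechin
Conditions: DDQ (2 equiv), 2-ethoxyethanol (excess), CH2Cl2, rt
Reagents that add atoms: 2-ethoxyethanol, CCOCCO
Why: DDQ benzylic oxidation, in which hydride abstraction at C4 gives a cation stabilized by the 5,7-dialkoxy ring A that the alcohol should trap trans to the C3 hydroxyl (4β).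

Step 3
Reactants: 3 tetra-O-benzyl-4β-(2-ethoxyethoxy)epicatechin
Product: 4 penta-O-benzyl-4β-(2-ethoxyethoxy)epicatechin
Conditions: NaH, BnBr, DMF, 0 °C → rt
Reagents that add atoms: benzyl bromide, BrCc1ccccc1
Why: Williamson etherification of the only free hydroxyl, which blocks O3 of unit 1 against the acylation of step 10 while the base-stable C4 ether is kept.

Step 4
Reactants: 4 penta-O-benzyl-4β-(2-ethoxyethoxy)epicatechin; 5 phloroglucinol dibenzyl ether [3,5-bis(benzyloxy)phenol]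
Product: 6 penta-O-benzylepicatechin-(4β→2)-phloroglucinol 3,5-dibenzyl ether (free phenol ortho to the flavanyl group)
Conditions: 5 (4 equiv), TMSOTf (0.1 equiv), CH2Cl2, −78 → −40 °C
Reagents that add atoms: none
Why: Lewis-acid-mediated Friedel–Crafts arylation of the flavan-4-yl cation, the reaction type that makes 4→8 interflavan bonds, in which attack trans to the C3 substituent gives 4β and the carbon flanked by OH and one benzyloxy group should win over the carbon between two benzyloxy groups, as C8 does over C6 in benzylated flavans.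

Step 5
Reactants: 7 tri-O-benzylgallaldehyde [3,4,5-tris(benzyloxy)benzaldehyde]; 8 ethyl 2-(diphenoxyphosphoryl)acetate
Product: 9 ethyl (Z)-3-[3,4,5-tris(benzyloxy)phenyl]prop-2-enoate
Conditions: NaH, THF, −78 → 0 °C
Reagents that add atoms: none
Why: Horner–Wadsworth–Emmons olefination in its Z-selective diaryl phosphonoacetate form, where fast irreversible elimination from the kinetic adduct should give the (Z)-cinnamate.

Step 6
Reactants: 9 ethyl (Z)-3-[3,4,5-tris(benzyloxy)phenyl]prop-2-enoate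
Product: 10 (Z)-3-[3,4,5-tris(benzyloxy)phenyl]prop-2-en-1-ol
Conditions: i-Bu2AlH (2.5 equiv), CH2Cl2, −78 °C; aq. potassium sodium tartrate
Reagents that add atoms: none
Why: 1,2-reduction of the enoate to the allylic alcohol by an aluminium hydride, which should leave the Z double bond and the benzyl ethers untouched.

Step 7
Reactants: 10 (Z)-3-[3,4,5-tris(benzyloxy)phenyl]prop-2-en-1-ol
Product: 11 cis-epoxy alcohol [(2R,3S)-3-[3,4,5-tris(benzyloxy)phenyl]oxiran-2-yl]methanol
Conditions: Ti(OiPr)4 (20 mol%), D-(−)-diethyl tartrate (24 mol%), t-BuOOH, 4 Å molecular sieves, CH2Cl2, −20 °C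
Reagents that add atoms: tert-butyl hydroperoxide, CC(C)(C)OO
Why: Katsuki–Sharpless asymmetric epoxidation, in which the D-tartrate complex should deliver oxygen to the face of the Z-allylic alcohol that gives the (2R,3S) cis-epoxide stereospecifically; this is the only stereocenter-setting catalytic event for unit 2, and any minor enantiomer would end as a separable diastereomer after step 9.

Step 8
Reactants: 11 cis-epoxy alcohol
Product: 12 cis-epoxy aldehyde (2S,3S)-3-[3,4,5-tris(benzyloxy)phenyl]oxirane-2-carbaldehyde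
Conditions: Dess–Martin periodinane, pyridine, CH2Cl2, 0 °C; used at once
Reagents that add atoms: none
Why: Dess–Martin oxidation under buffered conditions should convert the primary alcohol into the aldehyde without opening the epoxide or epimerizing the carbon next to the carbonyl.

Step 9
Reactants: 6 penta-O-benzylepicatechin-(4β→2)-phloroglucinol 3,5-dibenzyl ether; 12 cis-epoxy aldehyde
Product: 15 penta-O-benzylepicatechin-(4β→8)-penta-O-benzyl-4-hydroxyepigallocatechin (2,3-cis-flavan-3,4-diol of unit 2; C4 epimers), via titanium phenoxide 13 (not isolated), via titanium-chelated epoxy alkoxide 14 (not isolated)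
Conditions: Ti(OiPr)4 (1.05 equiv), toluene, rt, then vacuum (−i-PrOH); 12 (1.2 equiv), CH2Cl2, −20 °C → rt, then 35 °C; aq. tartaric acid
Reagents that add atoms: none
Why: Proposed new method: ligand exchange turns phenol 6 into its triisopropoxytitanium phenoxide 13, which binds aldehyde 12 and attacks it with the only free ortho carbon through a six-membered metal-templated transition state (C4a–C4); in the resulting chelate 14 the same titanium centre activates the 2,3-epoxy alkoxide so that the phenoxide oxygen opens the epoxide at the distal benzylic carbon (O1–C2). The closest known reaction types are the ortho-specific hydroxyalkylation of titanium and magnesium phenoxides by alpha-oxygenated aldehydes and the Ti(OiPr)4-mediated C3-selective opening of 2,3-epoxy alcohols by external nucleophiles; their combination in one flask with an internal phenoxide is the untested part. Ring C closes in a 6-endo-tet epoxide opening, favoured over the 5-exo mode by chelation of the epoxy alkoxide and by the 4-benzyloxy-substituted aryl group on C2. C3 keeps the configuration of the epoxide, C2 is formed with inversion, so the cis-epoxide is translated into the 2R,3R (2,3-cis) arrangement of epigallocatechin, while the carbinol C4 may form as either epimer without consequence because it is ionized in step 13. The step needs ortho C-attack on the aldehyde instead of attack by the para carbon or on the epoxide, and this is secured by the phenoxide–aldehyde template together with the fact that the second ortho position of 6 is occupied by unit 1.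

Step 10
Reactants: 15 flavan-3,4-diol of units 1 and 2; 16 tri-O-benzylgalloyl chloride [3,4,5-tris(benzyloxy)benzoyl chloride]
Product: 17 3,4-bis-O-(tri-O-benzylgalloyl) ester of 15
Conditions: 16 (3 equiv), Et3N, DMAP (cat.), CH2Cl2, 0 °C → rt
Reagents that add atoms: none
Why: DMAP-catalysed acylation of the only two free hydroxyls, which should install the C3 gallate of the target and at the same time turn the C4 oxygen into a leaving group.

Step 11
Reactants: 18 (+)-catechin
Product: 19 tetra-O-benzylcatechin (5,7,3',4'-benzyl ethers)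
Conditions: BnBr (4.4 equiv), K2CO3, DMF, 0 °C → rt
Reagents that add atoms: benzyl bromide, BrCc1ccccc1
Why: Williamson etherification of the four phenols as in step 1, with the C3 alcohol expected to stay free.

Step 12
Reactants: 3 tetra-O-benzyl-4β-(2-ethoxyethoxy)epicatechin; 19 tetra-O-benzylcatechin
Product: 20 octa-O-benzylprocyanidin B1 [tetra-O-benzylepicatechin-(4β→8)-tetra-O-benzylcatechin]
Conditions: 19 (4 equiv), TMSOTf (0.1 equiv), CH2Cl2, −78 °C
Reagents that add atoms: none
Why: Lewis-acid-promoted Friedel–Crafts coupling of the C4 cation from 3 with C8 of the benzylated catechin, the standard construction of 4→8 procyanidin bonds, in which the nucleophile should add trans to the C3 hydroxyl of the 2,3-cis electrophile (4β) and the excess of 19 suppresses oligomerization.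

Step 13
Reactants: 17 bis-gallate of units 1 and 2; 20 octa-O-benzylprocyanidin B1
Product: 21 protected tetramer (all 20 phenols and O3 of unit 1 benzylated; 3-OH of units 3 and 4 free)
Conditions: 20 (3 equiv), TMSOTf (0.2 equiv), CH2Cl2, −78 → −40 °C, slow addition of 17
Reagents that add atoms: none
Why: Friedel–Crafts interflavan coupling in which ionization of the C4 gallate gives the ring A-stabilized flavan-4-yl cation, the C3 gallate shields the α face by acyloxonium participation, and C8 of unit 3 (the least hindered nucleophilic carbon of 20) should therefore add from the β face to set the 3,4-trans (4β) configuration from either C4 epimer.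

Step 14
Reactants: 21 protected tetramer
Product: 22 epicatechin-(4β→8)-epigallocatechin 3-O-gallate-(4β→8)-epicatechin-(4β→8)-catechin (CNP0332815.1)
Conditions: H2 (1 atm), Pd(OH)2/C, THF/MeOH/H2O, rt
Reagents that add atoms: none
Why: hydrogenolysis of all 21 benzyl ethers under neutral conditions, which should leave the gallate ester, the interflavan C–C bonds and every stereocenter untouched.

## Compound list

1 | (−)-epicatechin, (2R,3R) | O[C@@H]1Cc2c(O)cc(O)cc2O[C@@H]1c1ccc(O)c(O)c1 | starting material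
2 | 5,7,3',4'-tetra-O-benzyl-(−)-epicatechin | O[C@@H]1Cc2c(OCc3ccccc3)cc(OCc3ccccc3)cc2O[C@@H]1c1ccc(OCc2ccccc2)c(OCc2ccccc2)c1 | intermediate
3 | 5,7,3',4'-tetra-O-benzyl-4β-(2-ethoxyethoxy)epicatechin (C4 ether trans to 3-OH) | CCOCCO[C@H]1c2c(OCc3ccccc3)cc(OCc3ccccc3)cc2O[C@H](c2ccc(OCc3ccccc3)c(OCc3ccccc3)c2)[C@@H]1O | intermediate
4 | 3,5,7,3',4'-penta-O-benzyl-4β-(2-ethoxyethoxy)epicatechin | CCOCCO[C@H]1c2c(OCc3ccccc3)cc(OCc3ccccc3)cc2O[C@H](c2ccc(OCc3ccccc3)c(OCc3ccccc3)c2)[C@@H]1OCc1ccccc1 | intermediate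
5 | 3,5-bis(benzyloxy)phenol (phloroglucinol dibenzyl ether) | Oc1cc(OCc2ccccc2)cc(OCc2ccccc2)c1 | starting material
6 | 3,5-bis(benzyloxy)-2-(3,5,7,3',4'-penta-O-benzylepicatechin-4β-yl)phenol | Oc1cc(OCc2ccccc2)cc(OCc2ccccc2)c1[C@H]1c2c(OCc3ccccc3)cc(OCc3ccccc3)cc2O[C@H](c2ccc(OCc3ccccc3)c(OCc3ccccc3)c2)[C@@H]1OCc1ccccc1 | intermediate
7 | 3,4,5-tris(benzyloxy)benzaldehyde | O=Cc1cc(OCc2ccccc2)c(OCc2ccccc2)c(OCc2ccccc2)c1 | starting material
8 | ethyl 2-(diphenoxyphosphoryl)acetate | CCOC(=O)CP(=O)(Oc1ccccc1)Oc1ccccc1 | starting material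
9 | ethyl (Z)-3-[3,4,5-tris(benzyloxy)phenyl]prop-2-enoate | CCOC(=O)/C=C\c1cc(OCc2ccccc2)c(OCc2ccccc2)c(OCc2ccccc2)c1 | intermediate
10 | (Z)-3-[3,4,5-tris(benzyloxy)phenyl]prop-2-en-1-ol | OC/C=C\c1cc(OCc2ccccc2)c(OCc2ccccc2)c(OCc2ccccc2)c1 | intermediate
11 | [(2R,3S)-3-[3,4,5-tris(benzyloxy)phenyl]oxiran-2-yl]methanol (cis-epoxide) | OC[C@H]1O[C@H]1c1cc(OCc2ccccc2)c(OCc2ccccc2)c(OCc2ccccc2)c1 | intermediate
12 | (2S,3S)-3-[3,4,5-tris(benzyloxy)phenyl]oxirane-2-carbaldehyde (cis-epoxide) | O=C[C@H]1O[C@H]1c1cc(OCc2ccccc2)c(OCc2ccccc2)c(OCc2ccccc2)c1 | intermediate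
13 | triisopropoxytitanium phenoxide of 6 | CC(C)O[Ti](OC(C)C)(OC(C)C)Oc1cc(OCc2ccccc2)cc(OCc2ccccc2)c1[C@H]1c2c(OCc3ccccc3)cc(OCc3ccccc3)cc2O[C@H](c2ccc(OCc3ccccc3)c(OCc3ccccc3)c2)[C@@H]1OCc1ccccc1 | intermediate (not isolated)
14 | diisopropoxytitanium chelate of the ortho-hydroxyalkylation adduct (phenoxide O and carbinol O on titanium, cis-epoxide intact, carbinol carbon unassigned) | CC(C)O[Ti]1(OC(C)C)Oc2c([C@H]3c4c(OCc5ccccc5)cc(OCc5ccccc5)cc4O[C@H](c4ccc(OCc5ccccc5)c(OCc5ccccc5)c4)[C@@H]3OCc3ccccc3)c(OCc3ccccc3)cc(OCc3ccccc3)c2C(O1)[C@H]1O[C@H]1c1cc(OCc2ccccc2)c(OCc2ccccc2)c(OCc2ccccc2)c1 | intermediate (not isolated)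
15 | 3,5,7,3',4'-penta-O-benzylepicatechin-(4β→8)-5,7,3',4',5'-penta-O-benzyl-4-hydroxyepigallocatechin (C2 and C3 of unit 2 as in epigallocatechin; C4 epimers) | O[C@@H]1C(O)c2c(OCc3ccccc3)cc(OCc3ccccc3)c([C@H]3c4c(OCc5ccccc5)cc(OCc5ccccc5)cc4O[C@H](c4ccc(OCc5ccccc5)c(OCc5ccccc5)c4)[C@@H]3OCc3ccccc3)c2O[C@@H]1c1cc(OCc2ccccc2)c(OCc2ccccc2)c(OCc2ccccc2)c1 | intermediate
16 | 3,4,5-tris(benzyloxy)benzoyl chloride | O=C(Cl)c1cc(OCc2ccccc2)c(OCc2ccccc2)c(OCc2ccccc2)c1 | starting material
17 | 3,4-bis-O-[3,4,5-tris(benzyloxy)benzoyl] ester of 15 (C4 epimers) | O=C(O[C@@H]1C(OC(=O)c2cc(OCc3ccccc3)c(OCc3ccccc3)c(OCc3ccccc3)c2)c2c(OCc3ccccc3)cc(OCc3ccccc3)c([C@H]3c4c(OCc5ccccc5)cc(OCc5ccccc5)cc4O[C@H](c4ccc(OCc5ccccc5)c(OCc5ccccc5)c4)[C@@H]3OCc3ccccc3)c2O[C@@H]1c1cc(OCc2ccccc2)c(OCc2ccccc2)c(OCc2ccccc2)c1)c1cc(OCc2ccccc2)c(OCc2ccccc2)c(OCc2ccccc2)c1 | intermediate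
18 | (+)-catechin, (2R,3S) | O[C@H]1Cc2c(O)cc(O)cc2O[C@@H]1c1ccc(O)c(O)c1 | starting material
19 | 5,7,3',4'-tetra-O-benzyl-(+)-catechin | O[C@H]1Cc2c(OCc3ccccc3)cc(OCc3ccccc3)cc2O[C@@H]1c1ccc(OCc2ccccc2)c(OCc2ccccc2)c1 | intermediate
20 | octa-O-benzylprocyanidin B1, tetra-O-benzylepicatechin-(4β→8)-tetra-O-benzylcatechin | c1c(OCc3ccccc3)cc(OCc3ccccc3)c2c1O[C@H](c1ccc(OCc3ccccc3)c(OCc3ccccc3)c1)[C@H](O)[C@H]2c1c(OCc3ccccc3)cc(OCc3ccccc3)c2c1O[C@H](c1ccc(OCc3ccccc3)c(OCc3ccccc3)c1)[C@@H](O)C2 | intermediate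
21 | protected tetramer: target with all 20 phenols and O3 of unit 1 as benzyl ethers (21 benzyl groups) | O=C(O[C@@H]1[C@@H](c2c(OCc5ccccc5)cc(OCc5ccccc5)c3c2O[C@H](c2ccc(OCc5ccccc5)c(OCc5ccccc5)c2)[C@H](O)[C@H]3c2c(OCc5ccccc5)cc(OCc5ccccc5)c3c2O[C@H](c2ccc(OCc5ccccc5)c(OCc5ccccc5)c2)[C@@H](O)C3)c2c(OCc5ccccc5)cc(OCc5ccccc5)c([C@H]3c4c(OCc5ccccc5)cc(OCc5ccccc5)cc4O[C@H](c4ccc(OCc5ccccc5)c(OCc5ccccc5)c4)[C@@H]3OCc5ccccc5)c2O[C@@H]1c1cc(OCc5ccccc5)c(OCc5ccccc5)c(OCc5ccccc5)c1)c1cc(OCc5ccccc5)c(OCc5ccccc5)c(OCc5ccccc5)c1 | intermediate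
22 | epicatechin-(4β→8)-epigallocatechin 3-O-gallate-(4β→8)-epicatechin-(4β→8)-catechin (CNP0332815.1) | O=C(O[C@@H]1[C@@H](c2c(O)cc(O)c3c2O[C@H](c2ccc(O)c(O)c2)[C@H](O)[C@H]3c2c(O)cc(O)c3c2O[C@H](c2ccc(O)c(O)c2)[C@@H](O)C3)c2c(O)cc(O)c([C@H]3c4c(O)cc(O)cc4O[C@H](c4ccc(O)c(O)c4)[C@@H]3O)c2O[C@@H]1c1cc(O)c(O)c(O)c1)c1cc(O)c(O)c(O)c1 | target

## Step count and risks

Total step count: 14.
Longest linear sequence: 8 steps (1, 2, 3, 4, 9, 10, 13, 14; the epoxy aldehyde branch 5, 6, 7, 8, 9, 10, 13, 14 is equally long).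

Steps most likely to fail:

1. Step 9 (proposed new method). The hindered phenoxide may attack the aldehyde sluggishly, the electron-rich ring may open the epoxide by Friedel–Crafts attack at carbon, the epoxide may close in the 5-exo mode to a dihydrobenzofuran, or the epoxy aldehyde may epimerize next to the carbonyl. Fallback (known chemistry, ring C of unit 2 taken from the chiral pool): it sets out from 4 and comes back at 21. Commercial (−)-epigallocatechin 3-O-gallate would be perbenzylated (BnBr, K2CO3, DMF) to octa-O-benzylepigallocatechin gallate F1. TMSOTf-mediated coupling of 4 with an excess of F1 should give, by attack of C8, the benzylated epicatechin-(4β→8)-epigallocatechin gallate F2. DDQ with 2-ethoxyethanol would oxidize its only benzylic methylene (C4 of unit 2) to the 4β-(2-ethoxyethoxy) dimer F3. Coupling of F3 with 20 under TMSOTf then gives 21.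

2. Step 13. The electrophile may self-condense through the free C8 of its unit 1, the cation may be attacked by C6 positions of 20, or the free 3-hydroxyls may trap the acyloxonium ion as orthoesters. Fallback (linear growth with cheap monomer nucleophiles in large excess instead of the dimer): it sets out from 17 and comes back at 21. 17 would be coupled (TMSOTf, CH2Cl2, −78 °C) with a large excess of monomer 2 to give the unit 1–unit 2–unit 3 trimer F4. DDQ with 2-ethoxyethanol would oxidize the only benzylic methylene (C4 of unit 3) to the 4β-(2-ethoxyethoxy) trimer F5. TMSOTf coupling of F5 with an excess of 19 then gives 21.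

3. Step 4. Arylation may occur at the carbon para to the phenol hydroxyl (between the two benzyloxy groups), or the phenol may be O-alkylated, so that regioisomers of 6 form. Fallback (the para carbon is blocked before the coupling): it sets out from 5 and comes back at 6. Para-selective bromination of 5 with Bu4NBr3 would give 4-bromo-3,5-bis(benzyloxy)phenol F6, whose only open carbons are the two equivalent ortho positions. TMSOTf coupling with 4 would give the bromo analogue of 6, 4-bromo-3,5-bis(benzyloxy)-2-(penta-O-benzylepicatechin-4β-yl)phenol F7. Bromine–lithium exchange (n-BuLi, 2.2 equiv, THF, −78 °C) followed by a methanol quench removes the blocking group and gives 6.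

## Further compounds

F1 | step 9 | octa-O-benzyl-(−)-epigallocatechin 3-O-gallate | O=C(O[C@@H]1Cc2c(OCc3ccccc3)cc(OCc3ccccc3)cc2O[C@@H]1c1cc(OCc2ccccc2)c(OCc2ccccc2)c(OCc2ccccc2)c1)c1cc(OCc2ccccc2)c(OCc2ccccc2)c(OCc2ccccc2)c1
F2 | step 9 | penta-O-benzylepicatechin-(4β→8)-octa-O-benzylepigallocatechin 3-O-gallate | O=C(O[C@@H]1Cc2c(OCc5ccccc5)cc(OCc5ccccc5)c([C@H]3c4c(OCc5ccccc5)cc(OCc5ccccc5)cc4O[C@H](c4ccc(OCc5ccccc5)c(OCc5ccccc5)c4)[C@@H]3OCc5ccccc5)c2O[C@@H]1c1cc(OCc5ccccc5)c(OCc5ccccc5)c(OCc5ccccc5)c1)c1cc(OCc5ccccc5)c(OCc5ccccc5)c(OCc5ccccc5)c1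
F3 | step 9 | 4β-(2-ethoxyethoxy) derivative of F2 at C4 of unit 2 | O=C(O[C@@H]1[C@@H](OCCOCC)c2c(OCc5ccccc5)cc(OCc5ccccc5)c([C@H]3c4c(OCc5ccccc5)cc(OCc5ccccc5)cc4O[C@H](c4ccc(OCc5ccccc5)c(OCc5ccccc5)c4)[C@@H]3OCc5ccccc5)c2O[C@@H]1c1cc(OCc5ccccc5)c(OCc5ccccc5)c(OCc5ccccc5)c1)c1cc(OCc5ccccc5)c(OCc5ccccc5)c(OCc5ccccc5)c1
F4 | step 13 | benzylated trimer of units 1, 2 and 3 (unit 3 = tetra-O-benzylepicatechin with free 3-OH and C4 methylene) | O=C(O[C@@H]1[C@@H](c2c(OCc5ccccc5)cc(OCc5ccccc5)c3c2O[C@H](c2ccc(OCc5ccccc5)c(OCc5ccccc5)c2)[C@H](O)C3)c2c(OCc5ccccc5)cc(OCc5ccccc5)c([C@H]3c4c(OCc5ccccc5)cc(OCc5ccccc5)cc4O[C@H](c4ccc(OCc5ccccc5)c(OCc5ccccc5)c4)[C@@H]3OCc5ccccc5)c2O[C@@H]1c1cc(OCc5ccccc5)c(OCc5ccccc5)c(OCc5ccccc5)c1)c1cc(OCc5ccccc5)c(OCc5ccccc5)c(OCc5ccccc5)c1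
F5 | step 13 | 4β-(2-ethoxyethoxy) derivative of F4 at C4 of unit 3 | O=C(O[C@@H]1[C@@H](c2c(OCc5ccccc5)cc(OCc5ccccc5)c3c2O[C@H](c2ccc(OCc5ccccc5)c(OCc5ccccc5)c2)[C@H](O)[C@H]3OCCOCC)c2c(OCc5ccccc5)cc(OCc5ccccc5)c([C@H]3c4c(OCc5ccccc5)cc(OCc5ccccc5)cc4O[C@H](c4ccc(OCc5ccccc5)c(OCc5ccccc5)c4)[C@@H]3OCc5ccccc5)c2O[C@@H]1c1cc(OCc5ccccc5)c(OCc5ccccc5)c(OCc5ccccc5)c1)c1cc(OCc5ccccc5)c(OCc5ccccc5)c(OCc5ccccc5)c1
F6 | step 4 | 4-bromo-3,5-bis(benzyloxy)phenol | Oc1cc(OCc2ccccc2)c(Br)c(OCc2ccccc2)c1
F7 | step 4 | 4-bromo-3,5-bis(benzyloxy)-2-(3,5,7,3',4'-penta-O-benzylepicatechin-4β-yl)phenol | Oc1cc(OCc2ccccc2)c(Br)c(OCc2ccccc2)c1[C@H]1c2c(OCc3ccccc3)cc(OCc3ccccc3)cc2O[C@H](c2ccc(OCc3ccccc3)c(OCc3ccccc3)c2)[C@@H]1OCc1ccccc1
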